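**Assumption:** 4,6-dibromoresorcinol, phloroglucinol and (S)-3-hydroxy-γ-butyrolactone are taken as cheap catalogue materials. Abbreviations: MOM = methoxymethyl; ArB = 2,4-bis(methoxymethoxy)-5-(3-methylbut-2-en-1-yl)phenyl.

## Retrosynthetic overview

1. Target ⇐ its tetrakis-MOM ether; ring C is closed last by an intramolecular Mitsunobu etherification (O1–C2, inversion) of an (R)-β-hydroxy ketone.
2. β-Hydroxy ketone ⇐ ortho-metallated ring A phenoxide + ring B β-hydroxy Weinreb amide (C4–C4a bond).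
3. Ring A piece ⇐ prenyl 3,5-bis(MOM-oxy)phenyl ether by an aromatic Claisen/Cope cascade (two [3,3] shifts): it makes the C6–prenyl bond and frees the phenol that becomes O1.
4. Weinreb amide ⇐ syn-selective 1,3-reduction of an aryl β-hydroxy ketone, then glycol cleavage: the carbinol centre of (S)-3-hydroxy-γ-butyrolactone sets C2 and ends as the C4 carbonyl carbon.
5. Aryl ketone ⇐ the lactone + a ring B aryllithium from 4,6-dibromoresorcinol; rings A and B are bought as arenes, ring C is the only ring formed.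

## Route

Step 1
Reactants: 1 4,6-dibromobenzene-1,3-diol (4,6-dibromoresorcinol)
Product: 2 1,5-dibromo-2,4-bis(methoxymethoxy)benzene
Conditions: MOMCl (2.5 equiv), i-Pr2NEt (3 equiv), CH2Cl2, 0 °C to rt
Reagents that add atoms: chloromethyl methyl ether, COCCl
Why: Williamson-type O-alkylation of both phenols gives acetal ethers that are stable to organolithium reagents, hydride, periodate and heat.

Step 2
Reactants: 2 1,5-dibromo-2,4-bis(methoxymethoxy)benzene
Product: 4 1-bromo-2,4-bis(methoxymethoxy)-5-(3-methylbut-2-en-1-yl)benzene, via aryllithium 3 (not isolated)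
Conditions: n-BuLi (1.0 equiv), THF, −78 °C; then CuBr·SMe2 (10 mol %), prenyl bromide (1.3 equiv), −78 to 0 °C
Reagents that add atoms: 1-bromo-3-methylbut-2-ene (prenyl bromide), CC(C)=CCBr
Why: a single bromine–lithium exchange on the symmetrical dibromide followed by copper-catalysed SN2 allylic substitution at the unhindered CH2 of prenyl bromide places the linear prenyl group at the future C5' without any regiochemical choice.

Step 3
Reactants: 4 1-bromo-2,4-bis(methoxymethoxy)-5-(3-methylbut-2-en-1-yl)benzene; 5 (4S)-4-hydroxyoxolan-2-one [(S)-3-hydroxy-γ-butyrolactone]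
Product: 8 (3S)-1-ArB-3,4-dihydroxybutan-1-one, via aryllithium 6 (not isolated), via lactone chloromagnesium alkoxide 7 (not isolated)
Conditions: 4, n-BuLi (1.05 equiv), THF, −78 °C; 5, i-PrMgCl (1.0 equiv), THF, −78 °C; combine at −78 °C, warm to −40 °C; aq NH4Cl
Reagents that add atoms: none
Why: nucleophilic acyl substitution of the aryllithium on the γ-lactone stops at the hemiketal alkoxide, so one aryl group is delivered and the purchased carbinol stereocentre, which is not touched, ends up β to the new aryl ketone.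

Step 4
Reactants: 8 (3S)-1-ArB-3,4-dihydroxybutan-1-one
Product: 10 (2S,4R)-4-ArB-butane-1,2,4-triol, via diethylboron chelate 9 (not isolated)
Conditions: Et2BOMe (1.2 equiv), THF/MeOH 4:1, −78 °C; NaBH4 (1.3 equiv), −78 °C; MeOH co-evaporation; recrystallisation
Reagents that add atoms: none
Why: Narasaka–Prasad reduction, in which external hydride attacks the six-membered boron chelate of the β-hydroxy ketone axially to give the syn-1,3-diol, so the purchased (S) carbinol fixes the new benzylic centre as R (dr typically ≥ 95:5, minor isomer removed here).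

Step 5
Reactants: 10 (2S,4R)-4-ArB-butane-1,2,4-triol
Product: 12 (3R)-3-ArB-3-hydroxypropanoic acid, via hydroxy aldehyde 11 (not isolated)
Conditions: NaIO4 (1.2 equiv), THF/H2O, 0 °C; crude aldehyde, NaClO2 (2 equiv), NaH2PO4 (2 equiv), 2-methylbut-2-ene (20 equiv), t-BuOH/H2O, 0 °C to rt
Reagents that add atoms: sodium chlorite, [Na+].[O-]Cl=O
Why: Malaprade glycol cleavage removes the terminal carbon as formaldehyde and turns the former controlling stereocentre into the aldehyde carbon (future C4), and the buffered Pinnick oxidation with a large excess of alkene scavenger takes it to the acid without touching the benzylic carbinol, the prenyl group or the MOM ethers.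

Step 6
Reactants: 12 (3R)-3-ArB-3-hydroxypropanoic acid
Product: 13 (3R)-3-ArB-3-hydroxy-N-methoxy-N-methylpropanamide
Conditions: MeNHOMe·HCl (1.5 equiv), EDC·HCl (1.3 equiv), HOBt (1 equiv), N-methylmorpholine (3 equiv), CH2Cl2, 0 °C to rt
Reagents that add atoms: N,O-dimethylhydroxylamine hydrochloride, CNOC.Cl
Why: carbodiimide amide coupling is much faster with the amine than with the hindered secondary alcohol and gives a Weinreb amide that accepts exactly one aryl nucleophile.

Step 7
Reactants: 14 benzene-1,3,5-triol (phloroglucinol)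
Product: 15 3,5-bis(methoxymethoxy)phenol
Conditions: MOMCl (2.0 equiv), i-Pr2NEt (2.2 equiv), DMF, 0 °C; chromatography (about 40 %, mono-ether recycled)
Reagents that add atoms: chloromethyl methyl ether, COCCl
Why: statistical O-alkylation of the threefold-symmetric triol, in which any two oxygens give the same product so only the degree of alkylation has to be separated.

Step 8
Reactants: 15 3,5-bis(methoxymethoxy)phenol
Product: 16 1,3-bis(methoxymethoxy)-5-[(3-methylbut-2-en-1-yl)oxy]benzene
Conditions: prenyl bromide (1.2 equiv), K2CO3 (2 equiv), acetone, reflux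
Reagents that add atoms: 1-bromo-3-methylbut-2-ene (prenyl bromide), CC(C)=CCBr
Why: Williamson ether synthesis on the only free phenol installs the allyl aryl ether needed for the rearrangement.

Step 9
Reactants: 16 1,3-bis(methoxymethoxy)-5-[(3-methylbut-2-en-1-yl)oxy]benzene
Product: 19 3,5-bis(methoxymethoxy)-4-(3-methylbut-2-en-1-yl)phenol, via ortho-dienone 17 (not isolated), via para-dienone 18 (not isolated)
Conditions: N,N-diethylaniline, 200 °C, sealed tube, 3 h
Reagents that add atoms: none
Why: aromatic Claisen rearrangement ([3,3]) to the ortho carbon gives a crowded dienone carrying the inverted 1,1-dimethylallyl group, which undergoes a Cope rearrangement ([3,3]) to the para carbon faster than it enolises in the aprotic amine, so tautomerisation leaves the linear prenyl group between the two MOM ethers and para to the freed phenol that will become O1.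

Step 10
Reactants: 19 3,5-bis(methoxymethoxy)-4-(3-methylbut-2-en-1-yl)phenol
Product: 20 2-iodo-3,5-bis(methoxymethoxy)-4-(3-methylbut-2-en-1-yl)phenol
Conditions: I2 (1.0 equiv), NaHCO3 (1.5 equiv), THF/H2O, 0 °C
Reagents that add atoms: iodine, II
Why: electrophilic aromatic iodination of the very electron-rich phenoxide is far faster than reversible iodonium formation at the alkene, and the two free ring positions are equivalent, so only one mono-iodide can form.

Step 11
Reactants: 20 2-iodo-3,5-bis(methoxymethoxy)-4-(3-methylbut-2-en-1-yl)phenol; 13 (3R)-3-ArB-3-hydroxy-N-methoxy-N-methylpropanamide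
Product: 23 (3R)-3-ArB-3-hydroxy-1-[6-hydroxy-2,4-bis(methoxymethoxy)-3-(3-methylbut-2-en-1-yl)phenyl]propan-1-one, via dilithiated phenoxide 21 (not isolated), via amide chloromagnesium alkoxide 22 (not isolated)
Conditions: 20 (1.3 equiv), n-BuLi (2.1 equiv per 20), THF, −78 °C; 13, i-PrMgCl (1.0 equiv), THF, −40 °C; combine, −78 to 0 °C; aq NH4Cl
Reagents that add atoms: none
Why: iodine–lithium exchange gives an ortho-lithiated phenoxide that adds once to the Weinreb amide, and because the chelated tetrahedral intermediate survives until the quench, the β-hydroxy ketone is only released at neutral pH and cannot undergo retro-aldol or elimination.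

Step 12
Reactants: 23 (3R)-3-ArB-3-hydroxy-1-[6-hydroxy-2,4-bis(methoxymethoxy)-3-(3-methylbut-2-en-1-yl)phenyl]propan-1-one
Product: 25 (2S)-2-ArB-5,7-bis(methoxymethoxy)-6-(3-methylbut-2-en-1-yl)-2,3-dihydro-4H-chromen-4-one, via alkoxyphosphonium phenoxide 24 (not isolated)
Conditions: PPh3 (1.5 equiv), DIAD (1.5 equiv), THF (0.02 M), 0 °C to rt
Reagents that add atoms: none
Why: intramolecular Mitsunobu etherification, in which the only free phenol (acidic, chelated to the ketone) displaces the activated benzylic oxygen in a 6-exo SN2 with inversion, turns the R carbinol into the 2S centre and fixes the prenyl group at C6.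

Step 13
Reactants: 25 (2S)-2-ArB-5,7-bis(methoxymethoxy)-6-(3-methylbut-2-en-1-yl)-2,3-dihydro-4H-chromen-4-one
Product: 26 (2S)-2-[2,4-dihydroxy-5-(3-methylbut-2-en-1-yl)phenyl]-5,7-dihydroxy-6-(3-methylbut-2-en-1-yl)-2,3-dihydro-4H-chromen-4-one (target)
Conditions: HCl (2 M in MeOH), 35 °C, monitored to completion
Reagents that add atoms: none
Why: acid-catalysed acetal exchange with methanol removes all four MOM groups as dimethoxymethane, while C2 is expected to hold because flavanones epimerise through base-mediated ring opening to the chalcone and dilute acid at this temperature is too mild to hydrate or cyclise the prenyl groups.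

## Compound list

1 | 4,6-dibromobenzene-1,3-diol | Oc1cc(O)c(Br)cc1Br | starting material
2 | 1,5-dibromo-2,4-bis(methoxymethoxy)benzene | COCOc1cc(OCOC)c(Br)cc1Br | intermediate
3 | [5-bromo-2,4-bis(methoxymethoxy)phenyl]lithium | [Li]c1cc(Br)c(OCOC)cc1OCOC | intermediate
4 | 1-bromo-2,4-bis(methoxymethoxy)-5-(3-methylbut-2-en-1-yl)benzene | Brc1cc(CC=C(C)C)c(OCOC)cc1OCOC | intermediate
5 | (4S)-4-hydroxyoxolan-2-one | O[C@@H]1COC(=O)C1 | starting material
6 | [2,4-bis(methoxymethoxy)-5-(3-methylbut-2-en-1-yl)phenyl]lithium | [Li]c1cc(CC=C(C)C)c(OCOC)cc1OCOC | intermediate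
7 | chloromagnesium (3S)-5-oxooxolan-3-olate | Cl[Mg]O[C@@H]1COC(=O)C1 | intermediate
8 | (3S)-1-[2,4-bis(methoxymethoxy)-5-(3-methylbut-2-en-1-yl)phenyl]-3,4-dihydroxybutan-1-one | OC[C@@H](O)CC(=O)c1cc(CC=C(C)C)c(OCOC)cc1OCOC | intermediate
9 | O3-diethylboryl derivative of 8 (boron chelated to the ketone oxygen) | CCB(CC)O[C@H](CO)CC(=O)c1cc(CC=C(C)C)c(OCOC)cc1OCOC | intermediate
10 | (2S,4R)-4-[2,4-bis(methoxymethoxy)-5-(3-methylbut-2-en-1-yl)phenyl]butane-1,2,4-triol | OC[C@@H](O)C[C@@H](O)c1cc(CC=C(C)C)c(OCOC)cc1OCOC | intermediate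
11 | (3R)-3-[2,4-bis(methoxymethoxy)-5-(3-methylbut-2-en-1-yl)phenyl]-3-hydroxypropanal | O=CC[C@@H](O)c1cc(CC=C(C)C)c(OCOC)cc1OCOC | intermediate
12 | (3R)-3-[2,4-bis(methoxymethoxy)-5-(3-methylbut-2-en-1-yl)phenyl]-3-hydroxypropanoic acid | OC(=O)C[C@@H](O)c1cc(CC=C(C)C)c(OCOC)cc1OCOC | intermediate
13 | (3R)-3-[2,4-bis(methoxymethoxy)-5-(3-methylbut-2-en-1-yl)phenyl]-3-hydroxy-N-methoxy-N-methylpropanamide | CON(C)C(=O)C[C@@H](O)c1cc(CC=C(C)C)c(OCOC)cc1OCOC | intermediate
14 | benzene-1,3,5-triol | Oc1cc(O)cc(O)c1 | starting material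
15 | 3,5-bis(methoxymethoxy)phenol | Oc1cc(OCOC)cc(OCOC)c1 | intermediate
16 | 1,3-bis(methoxymethoxy)-5-[(3-methylbut-2-en-1-yl)oxy]benzene | CC(C)=CCOc1cc(OCOC)cc(OCOC)c1 | intermediate
17 | 3,5-bis(methoxymethoxy)-6-(2-methylbut-3-en-2-yl)cyclohexa-2,4-dien-1-one | O=C1C=C(OCOC)C=C(OCOC)C1C(C)(C)C=C | intermediate
18 | 3,5-bis(methoxymethoxy)-4-(3-methylbut-2-en-1-yl)cyclohexa-2,5-dien-1-one | O=C1C=C(OCOC)C(CC=C(C)C)C(OCOC)=C1 | intermediate
19 | 3,5-bis(methoxymethoxy)-4-(3-methylbut-2-en-1-yl)phenol | Oc1cc(OCOC)c(CC=C(C)C)c(OCOC)c1 | intermediate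
20 | 2-iodo-3,5-bis(methoxymethoxy)-4-(3-methylbut-2-en-1-yl)phenol | Oc1cc(OCOC)c(CC=C(C)C)c(OCOC)c1I | intermediate
21 | lithium 2-lithio-3,5-bis(methoxymethoxy)-4-(3-methylbut-2-en-1-yl)phenoxide | [Li]Oc1cc(OCOC)c(CC=C(C)C)c(OCOC)c1[Li] | intermediate
22 | chloromagnesium alkoxide of 13 | CON(C)C(=O)C[C@@H](O[Mg]Cl)c1cc(CC=C(C)C)c(OCOC)cc1OCOC | intermediate
23 | (3R)-3-[2,4-bis(methoxymethoxy)-5-(3-methylbut-2-en-1-yl)phenyl]-3-hydroxy-1-[6-hydroxy-2,4-bis(methoxymethoxy)-3-(3-methylbut-2-en-1-yl)phenyl]propan-1-one | Oc1cc(OCOC)c(CC=C(C)C)c(OCOC)c1C(=O)C[C@@H](O)c1cc(CC=C(C)C)c(OCOC)cc1OCOC | intermediate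
24 | O-triphenylphosphonio derivative of 23 as its phenoxide zwitterion | [O-]c1cc(OCOC)c(CC=C(C)C)c(OCOC)c1C(=O)C[C@@H](O[P+](c1ccccc1)(c1ccccc1)c1ccccc1)c1cc(CC=C(C)C)c(OCOC)cc1OCOC | intermediate
25 | (2S)-2-[2,4-bis(methoxymethoxy)-5-(3-methylbut-2-en-1-yl)phenyl]-5,7-bis(methoxymethoxy)-6-(3-methylbut-2-en-1-yl)-2,3-dihydro-4H-chromen-4-one | CC(C)=CCc1cc([C@@H]2CC(=O)c3c(cc(OCOC)c(CC=C(C)C)c3OCOC)O2)c(OCOC)cc1OCOC | intermediate
26 | (2S)-2-[2,4-dihydroxy-5-(3-methylbut-2-en-1-yl)phenyl]-5,7-dihydroxy-6-(3-methylbut-2-en-1-yl)-2,3-dihydro-4H-chromen-4-one | CC(C)=CCc1cc([C@@H]2CC(=O)c3c(cc(O)c(CC=C(C)C)c3O)O2)c(O)cc1O | target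

## Summary

Total step count: 13.
Longest linear sequence: 9 steps (steps 1–6, then 11–13); the ring A branch (steps 7–10) joins at step 11.

The three steps most likely to fail are steps 3, 9 and 12.

Step 3 may fail because the aryllithium can act as a base on the hydroxy lactone and simply return the protonated arene. The fallback sets out from 5 and comes back at 8. Lactone 5 is opened with MeNHOMe·HCl and i-PrMgCl (THF, −20 °C) to (3S)-3,4-dihydroxy-N-methoxy-N-methylbutanamide F1. 2,2-Dimethoxypropane with catalytic PPTS converts it into 2-[(4S)-2,2-dimethyl-1,3-dioxolan-4-yl]-N-methoxy-N-methylacetamide F2. Aryllithium 6, made from 4 as before, adds once to give 1-ArB-2-[(4S)-2,2-dimethyl-1,3-dioxolan-4-yl]ethan-1-one F3, and 60 % aqueous AcOH at 40 °C removes the acetonide to give 8.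

Step 9 may fail because the ortho-dienone can enolise before the Cope shift and give the ortho 1,1-dimethylallyl phenol. The fallback keeps the same two [3,3] shifts but runs them on a substrate with an ortho carbonyl group, for which the para outcome is precedented. It sets out from 15 and comes back at 19. Ortho-formylation of 15 (MgCl2, Et3N, paraformaldehyde, MeCN, reflux) gives 2-hydroxy-4,6-bis(methoxymethoxy)benzaldehyde F4. O-Prenylation (prenyl bromide, K2CO3, DMF) gives 2,4-bis(methoxymethoxy)-6-[(3-methylbut-2-en-1-yl)oxy]benzaldehyde F5. The Claisen/Cope cascade (Eu(fod)3 10 mol %, CHCl3, 60 °C) gives 6-hydroxy-2,4-bis(methoxymethoxy)-3-(3-methylbut-2-en-1-yl)benzaldehyde F6. Pinnick oxidation gives 6-hydroxy-2,4-bis(methoxymethoxy)-3-(3-methylbut-2-en-1-yl)benzoic acid F7, which decarboxylates on warming in DMF (100 °C) to give 19.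

Step 12 may fail because the β-hydroxy ketone can eliminate to the chalcone, which recloses as racemate, or the electron-rich benzylic oxyphosphonium can ionise. The fallback removes the enolisable ketone from the substitution step and closes ring C by C–C bond formation; it does not remove the ionisation risk. It sets out from 13 (with 20) and comes back at 25. Intermolecular Mitsunobu etherification of 13 with iodophenol 20 (PPh3, DIAD, toluene, 0 °C) gives, with inversion, (3S)-3-ArB-3-[2-iodo-3,5-bis(methoxymethoxy)-4-(3-methylbut-2-en-1-yl)phenoxy]-N-methoxy-N-methylpropanamide F8. Iodine–magnesium exchange (i-PrMgCl·LiCl, THF, −40 °C) then triggers intramolecular acyl substitution on the Weinreb amide (Parham-type cyclisation) to give 25.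

## Further compounds

F1 | step 3 | (3S)-3,4-dihydroxy-N-methoxy-N-methylbutanamide | CON(C)C(=O)C[C@H](O)CO
F2 | step 3 | 2-[(4S)-2,2-dimethyl-1,3-dioxolan-4-yl]-N-methoxy-N-methylacetamide | CON(C)C(=O)C[C@H]1COC(C)(C)O1
F3 | step 3 | 1-[2,4-bis(methoxymethoxy)-5-(3-methylbut-2-en-1-yl)phenyl]-2-[(4S)-2,2-dimethyl-1,3-dioxolan-4-yl]ethan-1-one | O=C(C[C@H]1COC(C)(C)O1)c1cc(CC=C(C)C)c(OCOC)cc1OCOC
F4 | step 9 | 2-hydroxy-4,6-bis(methoxymethoxy)benzaldehyde | O=Cc1c(O)cc(OCOC)cc1OCOC
F5 | step 9 | 2,4-bis(methoxymethoxy)-6-[(3-methylbut-2-en-1-yl)oxy]benzaldehyde | O=Cc1c(OCC=C(C)C)cc(OCOC)cc1OCOC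
F6 | step 9 | 6-hydroxy-2,4-bis(methoxymethoxy)-3-(3-methylbut-2-en-1-yl)benzaldehyde | O=Cc1c(O)cc(OCOC)c(CC=C(C)C)c1OCOC
F7 | step 9 | 6-hydroxy-2,4-bis(methoxymethoxy)-3-(3-methylbut-2-en-1-yl)benzoic acid | OC(=O)c1c(O)cc(OCOC)c(CC=C(C)C)c1OCOC
F8 | step 12 | (3S)-3-[2,4-bis(methoxymethoxy)-5-(3-methylbut-2-en-1-yl)phenyl]-3-[2-iodo-3,5-bis(methoxymethoxy)-4-(3-methylbut-2-en-1-yl)phenoxy]-N-methoxy-N-methylpropanamide | CON(C)C(=O)C[C@H](Oc1cc(OCOC)c(CC=C(C)C)c(OCOC)c1I)c1cc(CC=C(C)C)c(OCOC)cc1OCOC
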